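**Plan**

1. Target numbering: tetrahydrofuran O1, C2 (3,4-dimethoxyphenyl), C3 (CH2OH), C4 (3,4,5-trimethoxybenzoyl), C5 (CH2); the three substituents are all cis (2R,3R,4R).
2. Cuts: first the aroyl C(=O)–aryl bond, giving 3,4,5-trimethoxyphenyllithium and a cis-fused γ-lactone that ties the C3 hydroxymethyl oxygen to the C4 acyl carbon (a temporary ring, absent from the target). Then the C2–aryl and C2–H bonds, giving a second aryllithium and the C2-symmetric bis-lactone of (2R,3R)-2,3-bis(hydroxymethyl)succinic acid. Last, the two C–CH2O bonds of that succinate.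
3. Feature used: the C3 CH2OH oxygen and the C4 ketone carbon are cis and 1,4-related (a masked γ-lactone), and O1–C2 with C3–C4–C5 is the reduced form of a second γ-lactone. The core is therefore a 3,7-dioxabicyclo[3.3.0]octane-2,6-dione with two homotopic carbonyl groups.
4. Forward: succinyl bis(oxazolidinone) → double benzyloxymethylation → hydrogenolysis closes both lactone rings at once → aryllithium addition and silane reduction turn one lactone into the 2-aryl tetrahydrofuran ring → the second aryllithium opens the remaining lactone to the aryl ketone and the free CH2OH.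
5. Stereochemistry: C3 and C4 from the (S)-4-benzyloxazolidinone auxiliary, their cis relationship locked by the ring fusion; C2 from hydride delivery to the convex face of the bicyclic oxocarbenium ion (aryl endo).

Key step: step 6

Remark on the chemistry: γ-hydroxy aryl ketones of this kind are in ring–chain equilibrium with their lactols; the lactol from the first aryllithium addition is written closed, the target open as in its SMILES.

**Step 1**
Reactants: 1 (S)-4-benzyl-1,3-oxazolidin-2-one (2 equiv); 2 succinyl chloride
Product: 3 (4S,4'S)-3,3'-(butane-1,4-dioyl)bis(4-benzyl-1,3-oxazolidin-2-one)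
Conditions: n-BuLi, THF, −78 °C; then 2 (0.5 equiv), −78 → 0 °C
Reagents that add atoms: none
Why: N-acylation of the lithiated oxazolidinone with the diacid chloride is the standard way to load this auxiliary and forms no stereocentre.

**Step 2**
Reactants: 3
Product: 5 (4S,4'S)-3,3'-{(2R,3R)-2,3-bis[(benzyloxy)methyl]butane-1,4-dioyl}bis(4-benzyl-1,3-oxazolidin-2-one), via mono-alkylated bis-imide 4 (not isolated)
Conditions: TiCl4, i-Pr2NEt, CH2Cl2, 0 °C; BnOCH2Cl, 0 °C; the sequence is run a second time in the same flask
Reagents that add atoms: benzyl chloromethyl ether, ClCOCc1ccccc1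
Why: Asymmetric alkylation of the chelated chlorotitanium Z-enolate of an N-acyl oxazolidinone (chiral-auxiliary enolate alkylation) should place each benzyloxymethyl group on the enolate face opposite the 4-benzyl group, so that each auxiliary sets its own α-carbon as R and the C2-symmetric (2R,3R) product results.

**Step 3**
Reactants: 5
Product: 7 (3aR,6aR)-tetrahydro-1H,3H-furo[3,4-c]furan-1,4-dione, via diol bis-imide 6 (not isolated)
Conditions: H2 (1 atm), Pd/C, EtOAc, rt; filter; camphorsulfonic acid (cat.), toluene, 50 °C
Reagents that add atoms: none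
Why: Hydrogenolysis of the two benzyl ethers frees two primary alcohols, each 1,4 to the distal imide carbonyl, which should close two γ-lactones by 5-exo-trig acyl transfer (lactonisation with release of the auxiliary), the (2R,3R) configuration leading directly to the only possible cis ring fusion without touching either stereocentre.

**Step 4**
Reactants: 7 (1.5 equiv); 8 4-bromo-1,2-dimethoxybenzene
Product: 11 (3aR,6aR)-4-(3,4-dimethoxyphenyl)-4-hydroxytetrahydro-1H,3H-furo[3,4-c]furan-1-one, via 3,4-dimethoxyphenyllithium 9 (not isolated), via lithium lactolate 10 (not isolated)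
Conditions: 8, n-BuLi, THF, −78 °C; cannulate into 7, THF, −78 °C; AcOH, −78 °C
Reagents that add atoms: none
Why: Bromine–lithium exchange followed by addition of the aryllithium to a γ-lactone (lactone-to-lactol addition) should stop at the tetrahedral lithium lactolate at −78 °C, the two carbonyl groups of 7 being homotopic so that either gives the same lactol, whose new hemiketal centre need not be controlled because it is planarised in step 5.

**Step 5**
Reactants: 11
Product: 12 (3aR,4R,6aR)-4-(3,4-dimethoxyphenyl)tetrahydro-1H,3H-furo[3,4-c]furan-1-one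
Conditions: Et3SiH, BF3·OEt2, CH2Cl2, −78 → −30 °C
Reagents that add atoms: none
Why: Ionic hydrogenation of the lactol (silane reduction of a hemiketal through its aryl-stabilised oxocarbenium ion) should deliver hydride to the convex face of the cis-fused bicycle, anti to the adjacent lactone CH2, which puts the aryl group endo and sets C2 of the target as R, cis to both ring-fusion substituents.

**Step 6**
Reactants: 12; 13 5-bromo-1,2,3-trimethoxybenzene
Product: 16 [(3R,4R,5R)-5-(3,4-dimethoxyphenyl)-4-(hydroxymethyl)oxolan-3-yl](3,4,5-trimethoxyphenyl)methanone, via 3,4,5-trimethoxyphenyllithium 14 (not isolated), via lithium lactolate 15 (not isolated)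
Conditions: 13, n-BuLi, THF, −78 °C; cannulate into 12, THF, −78 °C; AcOH, −78 °C, then pH 7 phosphate buffer
Reagents that add atoms: none
Why: Bromine–lithium exchange gives the aryllithium, which adds to the lactone carbonyl of 12 from the convex face; the tetrahedral adduct should be held as the bicyclic lithium lactolate 15 at −78 °C, so that no ketone is released before the acidic quench and a second addition is avoided. On protonation the lactol opens to the aryl ketone and the C3 hydroxymethyl group, so one operation forms the aroyl C–C bond, sets the ketone oxidation level and removes the temporary lactone ring. The closest known reaction type is the addition of an aryllithium to a γ-butyrolactone to give a γ-hydroxy aryl ketone or its lactol. No ring of the target is closed and no new stereocentre is kept: the lactolate carbon is transient and the three stereocentres of 12 are carried over unchanged. The selectivity needed is mono-addition and retention of the cis C3/C4 relationship next to the new ketone; the first is secured by the lactolate, the second by the ring fusion (enolisation of the lactone can only return the cis-fused bicycle) and by the cold acetic acid quench, before the α-stereocentre of the free ketone can equilibrate.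

**Compound list**

1 | (S)-4-benzyl-1,3-oxazolidin-2-one | O=C1N[C@@H](Cc2ccccc2)CO1 | starting material
2 | succinyl chloride (butanedioyl dichloride) | O=C(Cl)CCC(Cl)=O | starting material
3 | (4S,4'S)-3,3'-(butane-1,4-dioyl)bis(4-benzyl-1,3-oxazolidin-2-one) | O=C(CCC(=O)N1[C@@H](Cc2ccccc2)COC1=O)N1[C@@H](Cc2ccccc2)COC1=O | intermediate
4 | mono-alkylated bis-imide, (2R)-2-[(benzyloxy)methyl]succinyl bis[(S)-4-benzyloxazolidinone] | c1ccccc1COC[C@H](C(=O)N1[C@@H](Cc2ccccc2)COC1=O)CC(=O)N1[C@@H](Cc2ccccc2)COC1=O | intermediate
5 | (4S,4'S)-3,3'-{(2R,3R)-2,3-bis[(benzyloxy)methyl]butane-1,4-dioyl}bis(4-benzyl-1,3-oxazolidin-2-one) | c1ccccc1COC[C@H](C(=O)N1[C@@H](Cc2ccccc2)COC1=O)[C@H](COCc1ccccc1)C(=O)N1[C@@H](Cc2ccccc2)COC1=O | intermediate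
6 | diol bis-imide, (2R,3R)-2,3-bis(hydroxymethyl)succinyl bis[(S)-4-benzyloxazolidinone] | OC[C@H](C(=O)N1[C@@H](Cc2ccccc2)COC1=O)[C@H](CO)C(=O)N1[C@@H](Cc2ccccc2)COC1=O | intermediate
7 | (3aR,6aR)-tetrahydro-1H,3H-furo[3,4-c]furan-1,4-dione, the cis-fused C2-symmetric bis-lactone | O=C1OC[C@H](C(=O)OC2)[C@@H]12 | intermediate
8 | 4-bromo-1,2-dimethoxybenzene | COc1ccc(Br)cc1OC | starting material
9 | 3,4-dimethoxyphenyllithium | COc1ccc([Li])cc1OC | intermediate
10 | lithium lactolate of 11 (hemiketal carbon not fixed) | COc1ccc(C2([O-])OC[C@H](C(=O)OC3)[C@@H]23)cc1OC.[Li+] | intermediate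
11 | (3aR,6aR)-4-(3,4-dimethoxyphenyl)-4-hydroxytetrahydro-1H,3H-furo[3,4-c]furan-1-one (hemiketal carbon not fixed) | COc1ccc(C2(O)OC[C@H](C(=O)OC3)[C@@H]23)cc1OC | intermediate
12 | (3aR,4R,6aR)-4-(3,4-dimethoxyphenyl)tetrahydro-1H,3H-furo[3,4-c]furan-1-one, aryl endo | COc1ccc([C@@H]2OC[C@H](C(=O)OC3)[C@@H]23)cc1OC | intermediate
13 | 5-bromo-1,2,3-trimethoxybenzene | COc1cc(Br)cc(OC)c1OC | starting material
14 | 3,4,5-trimethoxyphenyllithium | COc1cc([Li])cc(OC)c1OC | intermediate
15 | bicyclic lithium lactolate from 12 and 14 (hemiketal carbon not fixed) | COc1ccc([C@@H]2OC[C@H](C([O-])(c4cc(OC)c(OC)c(OC)c4)OC3)[C@@H]23)cc1OC.[Li+] | intermediate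
16 | [(3R,4R,5R)-5-(3,4-dimethoxyphenyl)-4-(hydroxymethyl)oxolan-3-yl](3,4,5-trimethoxyphenyl)methanone | COc1ccc([C@@H]2OC[C@H](C(=O)c3cc(OC)c(OC)c(OC)c3)[C@@H]2CO)cc1OC | target

**Totals**

Total step count: 6. Longest linear sequence: 6 steps (1 → 3 → 5 → 7 → 11 → 12 → 16).

**Steps most likely to fail**

Step 2. The second enolisation and alkylation may stall or lose face selectivity next to the first stereocentre, or the succinyl enolate may attack the distal imide carbonyl through oxygen. Fallback, setting out from 2 and returning at 7: 2 would be esterified with tert-butanol and pyridine to di-tert-butyl succinate F1. Its dianion (LiN(i-Pr)2, 2.2 equiv, THF, −78 °C) would be alkylated twice with benzyl chloromethyl ether to di-tert-butyl 2,3-bis[(benzyloxy)methyl]succinate F2, a mixture of diastereomers. Hydrogenolysis (H2, Pd/C) and treatment with CF3CO2H would remove the benzyl and tert-butyl groups and close the racemic cis-fused bis-lactone F3; the diastereomer that cannot close the second ring would be epimerised through its enolisable lactone with DBU and recycled. Preparative chiral SFC would then supply 7.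

Step 4. Both lactone carbonyls may react, and enolisation with β-elimination of the acyloxy group may compete with addition. Fallback, setting out from 5 and returning at 11: 5 would be hydrolysed (LiOH, H2O2, THF–H2O, 0 °C) to (2R,3R)-2,3-bis[(benzyloxy)methyl]butanedioic acid F4, and Ac2O would close (3R,4R)-3,4-bis[(benzyloxy)methyl]oxolane-2,5-dione F5. Aryllithium 9 at −78 °C should open this C2-symmetric anhydride once only, because the carboxylate set free cannot react again, to give (2R,3R)-2,3-bis[(benzyloxy)methyl]-4-(3,4-dimethoxyphenyl)-4-oxobutanoic acid F6. Hydrogenolysis of the two benzyl ethers (H2, Pd/C, EtOAc) would free both hydroxymethyl groups, which close the lactone and the hemiketal to give 11.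

Step 6. The lactolate may collapse early and allow over-addition, or the stereocentre α to the new ketone may epimerise during work-up. Fallback, setting out from 12 and returning at 16: 12 would be reduced with i-Bu2AlH (toluene, −78 °C) to the lactol (3aR,4R,6aR)-4-(3,4-dimethoxyphenyl)hexahydrofuro[3,4-c]furan-1-ol F7. Aryllithium 14 (2.2 equiv, THF, −78 °C) would add to its hydroxy aldehyde form to give the diol [(3R,4R,5R)-5-(3,4-dimethoxyphenyl)-4-(hydroxymethyl)oxolan-3-yl](3,4,5-trimethoxyphenyl)methanol F8, as a mixture at the carbinol carbon. MnO2 in CH2Cl2 should then oxidise only the benzylic alcohol to give 16.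

**Further compounds**

F1 | step 2 | di-tert-butyl succinate | CC(C)(C)OC(=O)CCC(=O)OC(C)(C)C
F2 | step 2 | di-tert-butyl 2,3-bis[(benzyloxy)methyl]succinate (mixture of diastereomers) | CC(C)(C)OC(=O)C(COCc1ccccc1)C(COCc1ccccc1)C(=O)OC(C)(C)C
F3 | step 2 | racemic cis-fused tetrahydro-1H,3H-furo[3,4-c]furan-1,4-dione | O=C1OCC2C(=O)OCC12
F4 | step 4 | (2R,3R)-2,3-bis[(benzyloxy)methyl]butanedioic acid | c1ccccc1COC[C@H](C(=O)O)[C@H](COCc1ccccc1)C(=O)O
F5 | step 4 | (3R,4R)-3,4-bis[(benzyloxy)methyl]oxolane-2,5-dione | c1ccccc1COC[C@@H]2C(=O)OC(=O)[C@H]2COCc1ccccc1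
F6 | step 4 | (2R,3R)-2,3-bis[(benzyloxy)methyl]-4-(3,4-dimethoxyphenyl)-4-oxobutanoic acid | c1ccccc1COC[C@H](C(=O)O)[C@H](COCc1ccccc1)C(=O)c1ccc(OC)c(OC)c1
F7 | step 6 | (3aR,4R,6aR)-4-(3,4-dimethoxyphenyl)hexahydrofuro[3,4-c]furan-1-ol (lactol carbon not fixed) | COc1ccc([C@@H]2OC[C@H](C(O)OC3)[C@@H]23)cc1OC
F8 | step 6 | [(3R,4R,5R)-5-(3,4-dimethoxyphenyl)-4-(hydroxymethyl)oxolan-3-yl](3,4,5-trimethoxyphenyl)methanol (carbinol carbon not fixed) | COc1ccc([C@@H]2OC[C@H](C(O)c3cc(OC)c(OC)c(OC)c3)[C@@H]2CO)cc1OC
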